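**Strategy.** The lactone chain C19–O–C18 joins the quaternary C5 to C4, so an acrylate on the C19 oxygen can deliver the dienophile C3=C4 to a diene C5=C10–C1=C2 whose central bond sits in ring C and is therefore fixed s-cis. One intramolecular Diels–Alder step thus forms C4–C5 and C2–C3, closes ring B and the γ-lactone and sets C5. The precursor is a furan-fused tricycle (rings A and C) carrying the 7α-acetate, the C19 acrylate and a C2 silyl dienol ether; it is built from a ketal-protected cyclohexenone by asymmetric conjugate methylation, alkylation, Nozaki–Hiyama–Kishi closure of ring C and two triflate couplings. Enone reduction, C3–C4 dehydrogenation and Luche reduction finish the target.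

Key step: step 18

Remark (locants): clerodane numbering is used; ring A = C5–C10, ring B = C1–C5 + C10, ring C = C1, C10, C9, C11, C12, C13, C16; furan = C13–C16 + O; C17 on C8, C19 on C5, C20 on C9, C18 = lactone C=O; α is the face of C19 and C20, β the face of H10.

Remark (structure check): the target reads as H1 α, 2-OH α, C19 α, 7-OAc α, C17 α, C20 α, H10 β (1S,2S,5S,7R,8S,9R,10R); compounds 28 and 29 below carry the same C7, C8 and C9 configurations and the Z enol ether that leads to a 19α, 4β-H, 2β-siloxy adduct, so no descriptor needed correction.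

Remark (precursor design): the acrylate is attached before the C2 aldehyde exists, because a free C19 alcohol beside the cis-placed enal would close to a six-membered lactol; the silyl dienol ether is made last and the C12 ketone is left free.

Assumption: the copper–phosphoramidite methyl addition in step 3 is taken to follow the facial sense known for 2-methylcyclohex-2-enone; if the ketal reverses it, the antipodal ligand is used.

Step 1
Reactants: 1 1,4-dioxaspiro[4.5]dec-6-en-8-one
Product: 2 7-iodo-1,4-dioxaspiro[4.5]dec-6-en-8-one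
Conditions: I2, pyridine, CH2Cl2, 0 °C to rt
Reagents that add atoms: iodine, II
Why: α-Iodination of a cyclic enone by pyridine-mediated conjugate addition, iodination and elimination (Johnson iodination, a Baylis–Hillman-type process) should place iodine only on the α-carbon, and the ketal is inert to it.

Step 2
Reactants: 2 7-iodo-1,4-dioxaspiro[4.5]dec-6-en-8-one
Product: 3 7-methyl-1,4-dioxaspiro[4.5]dec-6-en-8-one
Conditions: MeB(OH)2, PdCl2(dppf) (cat.), K2CO3, dioxane/H2O, 80 °C
Reagents that add atoms: methylboronic acid, CB(O)O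
Why: Suzuki–Miyaura coupling of the electron-poor α-iodoenone with methylboronic acid should replace iodine by the methyl group that becomes C20.

Step 3
Reactants: 3 7-methyl-1,4-dioxaspiro[4.5]dec-6-en-8-one
Product: 5 (6S)-6,7-dimethyl-8-(trimethylsilyloxy)-1,4-dioxaspiro[4.5]dec-7-ene, via dimethylaluminium enolate 4 (not isolated)
Conditions: Me3Al, Cu(O2CC4H3S) (copper thiophene-2-carboxylate, cat.), (R,S,S)-binaphthyl bis(1-phenylethyl)phosphoramidite (cat.), Et2O, −30 °C; then Me3SiOTf, THF, −30 °C to rt
Reagents that add atoms: trimethylaluminium, C[Al](C)C; trimethylsilyl trifluoromethanesulfonate, C[Si](C)(C)OS(=O)(=O)C(F)(F)F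
Why: Copper–phosphoramidite-catalysed asymmetric conjugate addition of Me3Al (Alexakis-type) to the α-methyl enone should deliver the C17 methyl to one face of the β-carbon under ligand control and so set C8, and silylation of enolate 4 keeps the enolate regiochemistry for the next step.

Step 4
Reactants: 5 (6S)-6,7-dimethyl-8-(trimethylsilyloxy)-1,4-dioxaspiro[4.5]dec-7-ene; 6 2-bromo-N-methoxy-N-methylacetamide
Product: 8 2-[(6S,7S)-6,7-dimethyl-8-oxo-1,4-dioxaspiro[4.5]decan-7-yl]-N-methoxy-N-methylacetamide, via lithium enolate 7 (not isolated)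
Conditions: MeLi, THF, 0 °C; then 6, DMPU, −78 to −20 °C
Reagents that add atoms: none
Why: MeLi cleaves the silyl enol ether to the regiodefined tetrasubstituted lithium enolate 7, whose SN2 alkylation by the activated α-bromo amide should occur on the face opposite to the adjacent pseudoaxial C8 methyl, which makes C9 quaternary with C20 cis to C17 (enolate alkylation under 1,2-induction).

Step 5
Reactants: 8 2-[(6S,7S)-6,7-dimethyl-8-oxo-1,4-dioxaspiro[4.5]decan-7-yl]-N-methoxy-N-methylacetamide
Product: 10 (6S,7S)-7-[2-(methoxy(methyl)amino)-2-oxoethyl]-6,7-dimethyl-1,4-dioxaspiro[4.5]dec-8-en-8-yl triflate, via lithium enolate 9 (not isolated)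
Conditions: LiN(i-Pr)2, THF, −78 °C; then Comins' reagent [N-(5-chloropyridin-2-yl)triflimide], −78 to 0 °C
Reagents that add atoms: Comins' reagent, Clc1ccc(nc1)N(S(=O)(=O)C(F)(F)F)S(=O)(=O)C(F)(F)F
Why: The C10 ketone can enolise only towards C5 because C9 is quaternary, so kinetic deprotonation and O-sulfonylation should give a single enol triflate (enol triflate formation).

Step 6
Reactants: 10 (6S,7S)-7-[2-(methoxy(methyl)amino)-2-oxoethyl]-6,7-dimethyl-1,4-dioxaspiro[4.5]dec-8-en-8-yl triflate; 11 3-bromofuran-2-carbaldehyde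
Product: 15 (6S,7S)-7-[2-(2-formylfuran-3-yl)-2-oxoethyl]-6,7-dimethyl-1,4-dioxaspiro[4.5]dec-8-en-8-yl triflate, via lithium amino alkoxide 12 (not isolated), via 3-lithiofuran 13 (not isolated), via furylmagnesium bromide 14 (not isolated)
Conditions: 11, LiN(Me)CH2CH2NMe2, THF, −78 °C; t-BuLi (2 equiv.), −78 °C; MgBr2·OEt2; then 10, −78 to 0 °C; aq. NH4Cl
Reagents that add atoms: none
Why: Temporary protection of the aldehyde as its lithium α-amino alkoxide (Comins protocol) allows bromine–lithium exchange at the furan 3-position, and the derived Grignard reagent should acylate once at the Weinreb amide through the stable chelate while leaving the alkenyl triflate alone (Weinreb ketone synthesis).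

Step 7
Reactants: 15 (6S,7S)-7-[2-(2-formylfuran-3-yl)-2-oxoethyl]-6,7-dimethyl-1,4-dioxaspiro[4.5]dec-8-en-8-yl triflate
Product: 16 tricyclic C1 carbinol (rings A and C plus furan; C5=C10 alkene, C7 ethylene ketal, C12 ketone, 8α,9α-dimethyl; both C1 epimers)
Conditions: CrCl2, NiCl2 (cat.), DMF (0.005 M), rt
Reagents that add atoms: none
Why: Nozaki–Hiyama–Kishi reaction: nickel-catalysed formation of an alkenylchromium species at C10 and its addition to the aldehyde, which chromium selects over the ketone, should close the seven-membered ring C; the C1 carbinol configuration is not controlled and is removed in step 8.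

Step 8
Reactants: 16 tricyclic C1 carbinol
Product: 17 tricyclic dienone (C1 and C12 ketones, C5=C10, C7 ketal)
Conditions: MnO2, CH2Cl2, rt
Reagents that add atoms: none
Why: MnO2 oxidises the doubly activated (allylic and furfurylic) C1 alcohol to the cross-conjugated ketone under neutral conditions that spare the ketal (allylic alcohol oxidation).

Step 9
Reactants: 17 tricyclic dienone
Product: 19 C1 enol triflate bearing 5-[(isopropoxydimethylsilyl)methyl] (C1=C10; C7 ketal; C12 ketone; C5 not controlled), via magnesium enolate 18 (not isolated)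
Conditions: (i-PrO)Me2SiCH2MgCl [from (i-PrO)Me2SiCH2Cl, Mg], CuBr·SMe2, THF, −78 to −40 °C; then Comins' reagent, −78 to 0 °C
Reagents that add atoms: [(isopropoxydimethylsilyl)methyl]magnesium chloride, CC(C)O[Si](C)(C)C[Mg]Cl; Comins' reagent, Clc1ccc(nc1)N(S(=O)(=O)C(F)(F)F)S(=O)(=O)C(F)(F)F
Why: A magnesium cuprate made from Tamao's silylmethyl Grignard reagent should add 1,4 to C5, the β-carbon of the C1 enone, in preference to the ketones, and O-triflation of enolate 18 fixes the C1=C10 bond (conjugate addition, enolate trapping); the C5 configuration is not needed because C5 becomes sp2 in step 17.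

Step 10
Reactants: 19 C1 enol triflate bearing the 5-silylmethyl group
Product: 20 19-hydroxy enol triflate (C7 ketal, C12 ketone)
Conditions: KF, KHCO3, 30% H2O2, THF/MeOH, rt
Reagents that add atoms: hydrogen peroxide, OO
Why: Tamao–Fleming oxidation converts the C–Si bond of the alkoxysilane into C–OH under mildly basic peroxide conditions that an enol triflate and an aryl ketone should tolerate, which unveils the C19 alcohol.

Step 11
Reactants: 20 19-hydroxy enol triflate
Product: 21 19-hydroxy 7,12-diketone enol triflate
Conditions: 1 M HCl, THF, rt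
Reagents that add atoms: water, O
Why: Aqueous acid hydrolyses the dioxolane to the C7 ketone (ketal hydrolysis); this is done only now, with C5 sp3, so that the ketone is never β,γ to a ring alkene, and short exposure should keep the α-stereocentre C8 intact.

Step 12
Reactants: 21 19-hydroxy 7,12-diketone enol triflate
Product: 22 7α,19-diol enol triflate (C12 ketone)
Conditions: LiBH(s-Bu)3, THF, −78 °C; then aq. NaOH, H2O2
Reagents that add atoms: none
Why: The bulky hydride should attack the cyclohexanone from the equatorial β side, away from the axial C20 methyl, to give the axial 7α-alcohol cis to the C8 methyl, and should leave the hindered, vinylogous-ester-like furyl ketone untouched (diastereoselective ketone reduction).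

Step 13
Reactants: 22 7α,19-diol enol triflate; 23 acryloyl chloride
Product: 24 19-acrylate 7α-alcohol enol triflate
Conditions: 2,4,6-collidine, CH2Cl2, −78 °C
Reagents that add atoms: none
Why: Acylation with one equivalent of acryloyl chloride at low temperature should take place only at the primary C19 alcohol, the axial secondary C7 alcohol being far more hindered (selective esterification).

Step 14
Reactants: 24 19-acrylate 7α-alcohol enol triflate
Product: 25 19-acrylate 7α-acetate enol triflate
Conditions: Ac2O, DMAP, Et3N, CH2Cl2, rt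
Reagents that add atoms: acetic anhydride, CC(=O)OC(C)=O
Why: DMAP-catalysed acyl transfer (Steglich-type acetylation) esterifies the remaining hindered 7α-alcohol and completes the acetate of the target.

Step 15
Reactants: 25 19-acrylate 7α-acetate enol triflate
Product: 26 allylic alcohol (C2 hydroxymethyl on C1=C10)
Conditions: Bu3SnCH2OH, Pd(PPh3)4 (cat.), LiCl, BHT, dioxane, 90 °C
Reagents that add atoms: (tributylstannyl)methanol, CCCC[Sn](CCCC)(CCCC)CO
Why: Migita–Kosugi–Stille coupling of the enol triflate with (tributylstannyl)methanol should transfer the hydroxymethyl group to C1 and so introduce C2 at the alcohol oxidation level in the presence of acrylate and acetate.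

Step 16
Reactants: 26 allylic alcohol
Product: 27 enal (C2 aldehyde on C1=C10; H5 as the only γ-hydrogen)
Conditions: MnO2, CH2Cl2, rt
Reagents that add atoms: none
Why: MnO2 oxidises the allylic C2 alcohol to the conjugated enal without touching esters or the furyl ketone (allylic oxidation), and no free C19 alcohol is present that could trap the aldehyde as a lactol.

Step 17
Reactants: 27 enal
Product: 28 tricyclic siloxydiene acrylate (C5=C10–C1=C2–OSi, Z enol ether, 7α-OAc, C12 ketone)
Conditions: TBSOTf (1.2 equiv.), Et3N, CH2Cl2, −78 to 0 °C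
Reagents that add atoms: tert-butyldimethylsilyl trifluoromethanesulfonate, CC(C)(C)[Si](C)(C)OS(=O)(=O)C(F)(F)F
Why: O-Silylation of the enal and removal of the only γ-hydrogen (H5) by Et3N gives the silyl dienol ether (soft vinylogous enolisation); reaction through the s-trans enal should place oxygen trans to C10, and the neopentyl-flanked C12 ketone should stay free with one equivalent of reagent.

Step 18
Reactants: 28 tricyclic siloxydiene acrylate
Product: 29 pentacyclic cycloadduct (C1=C10 alkene, cis-fused saturated γ-lactone, 19α, 4β-H, 2β-OSi)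
Conditions: PhMe (0.005 M), BHT, N,O-bis(trimethylsilyl)acetamide (0.2 equiv.), base-washed sealed tube, 170 °C
Reagents that add atoms: none
Why: Thermal, concerted but asynchronous [4+2] cycloaddition of the acrylate C3=C4 onto the diene C5=C10–C1=C2, whose s-cis shape is enforced because C9, C10, C1 and C16 are all members of ring C; the closest known reaction type is the ester-tethered intramolecular Diels–Alder reaction of 2-(acyloxymethyl)-1-vinylcyclohexenes that gives fused γ-lactones with an angular quaternary carbon. Ring B closes as the new cyclohexene (bonds C4–C5 and C2–C3), and the γ-lactone closes as the five-membered ring C5–C19–O–C18–C4 in the fused mode, because the three-atom tether can reach C5 only with C18 exo. C5 is set by π-facial choice: the dienophile should come from the β face, away from the pseudoaxial C20 methyl on C9 and the 7α-acetoxy group, so that C19 ends α and cis to C20. C4 follows from the exo tether (H4 β, cis-lactone) and C2 from the Z enol ether (OSi β); both centres are erased later. The step needs facial selectivity and the tether-dictated regiochemistry, which runs against the polar preference of a 1-siloxydiene; the first rests on the C9 and C7 substituents and the second on the short tether. Radical inhibitor, a silylating acid scavenger and high dilution should hold back polymerisation, enol ether hydrolysis and a [1,5]-hydrogen shift from C19 to C2.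

Step 19
Reactants: 29 pentacyclic cycloadduct
Product: 30 2β-allylic alcohol
Conditions: HF·pyridine, pyridine, THF, 0 °C to rt
Reagents that add atoms: none
Why: Fluoride-assisted Si–O cleavage removes the allylic silyl ether and leaves acetate, lactone and ketone alone (desilylation).

Step 20
Reactants: 30 2β-allylic alcohol
Product: 31 C2 enone (C1=C10 conjugated to C2=O)
Conditions: Dess–Martin periodinane, NaHCO3, CH2Cl2, 0 °C to rt
Reagents that add atoms: none
Why: Dess–Martin oxidation converts the allylic alcohol into the C2 ketone under buffered, neutral conditions and thereby erases the C2 centre.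

Step 21
Reactants: 31 C2 enone
Product: 32 saturated C2 ketone (H10 β, H1 α, furan carbon equatorial)
Conditions: Mn(dpm)3 [tris(2,2,6,6-tetramethylheptane-3,5-dionato)manganese, cat.], PhSiH3, t-BuOOH, i-PrOH, rt; then DBU (cat.), CH2Cl2, rt
Reagents that add atoms: none
Why: Metal-hydride hydrogen-atom transfer (Mukaiyama-type conjugate reduction under Magnus or Shenvi conditions) should deliver a hydrogen atom to C10 from the β face, the α face being blocked by the axial C19 and C20 groups, which sets H10 trans to both; the stabilised C1 radical is then reduced and DBU equilibrates C1 to the isomer with the furan carbon equatorial (H1 α).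

Step 22
Reactants: 32 saturated C2 ketone
Product: 34 C3=C4 ene-dione (2-oxo analogue of the target), via bis(trimethylsilyl) enol ether 33 (not isolated)
Conditions: LiN(i-Pr)2 (2.5 equiv.), Me3SiCl, THF, −78 °C; then Pd(OAc)2 (2.2 equiv.), MeCN, rt; 1 M HCl work-up
Reagents that add atoms: none
Why: Kinetic deprotonation with in situ silylation should take a C3 hydrogen, H1 being tertiary and shielded by the syn-axial C19 and C20 groups, and Saegusa–Ito oxidation of enol ether 33 gives the C3=C4 enone by β-hydride elimination of H4; the C12 enol ether has no β-hydrogen and returns the ketone on acidic work-up.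

Step 23
Reactants: 34 C3=C4 ene-dione
Product: 35 CNP0182929.1 (target)
Conditions: NaBH4, CeCl3·7H2O, MeOH, −78 °C
Reagents that add atoms: none
Why: Luche reduction: the cerium-modified borohydride should attack the enone carbonyl 1,2 along the axial β trajectory and give the equatorial 2α-alcohol trans to the furan carbon, while the C12 ketone (a vinylogous ester through the furan oxygen) and the lactone are much less electrophilic.

**Compound list**

1 | 1,4-dioxaspiro[4.5]dec-6-en-8-one | O=C1C=CC2(CC1)OCCO2 | starting material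
2 | 7-iodo-1,4-dioxaspiro[4.5]dec-6-en-8-one | O=C1C(I)=CC2(CC1)OCCO2 | intermediate
3 | 7-methyl-1,4-dioxaspiro[4.5]dec-6-en-8-one | O=C1C(C)=CC2(CC1)OCCO2 | intermediate
4 | dimethylaluminium enolate of (6S)-6,7-dimethyl-1,4-dioxaspiro[4.5]decan-8-one | C[C@H]1C(C)=C(O[Al](C)C)CCC12OCCO2 | intermediate (not isolated)
5 | (6S)-6,7-dimethyl-8-(trimethylsilyloxy)-1,4-dioxaspiro[4.5]dec-7-ene | C[C@H]1C(C)=C(O[Si](C)(C)C)CCC12OCCO2 | intermediate
6 | 2-bromo-N-methoxy-N-methylacetamide | CON(C)C(=O)CBr | starting material
7 | lithium enolate corresponding to 5 | C[C@H]1C(C)=C(O[Li])CCC12OCCO2 | intermediate (not isolated)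
8 | 2-[(6S,7S)-6,7-dimethyl-8-oxo-1,4-dioxaspiro[4.5]decan-7-yl]-N-methoxy-N-methylacetamide | CON(C)C(=O)C[C@@]1(C)[C@H](C)C2(OCCO2)CCC1=O | intermediate
9 | lithium 8,9-enolate of 8 | CON(C)C(=O)C[C@@]1(C)[C@H](C)C2(OCCO2)CC=C1O[Li] | intermediate (not isolated)
10 | (6S,7S)-7-[2-(methoxy(methyl)amino)-2-oxoethyl]-6,7-dimethyl-1,4-dioxaspiro[4.5]dec-8-en-8-yl triflate | CON(C)C(=O)C[C@@]1(C)[C@H](C)C2(OCCO2)CC=C1OS(=O)(=O)C(F)(F)F | intermediate
11 | 3-bromofuran-2-carbaldehyde | O=Cc1occc1Br | starting material
12 | lithium α-amino alkoxide of 11 with N,N,N'-trimethylethylenediamide | [Li]OC(N(C)CCN(C)C)c1occc1Br | intermediate (not isolated)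
13 | 3-lithio derivative of 12 | [Li]OC(N(C)CCN(C)C)c1occc1[Li] | intermediate (not isolated)
14 | 3-(bromomagnesio) derivative of 12 | [Li]OC(N(C)CCN(C)C)c1occc1[Mg]Br | intermediate (not isolated)
15 | (6S,7S)-7-[2-(2-formylfuran-3-yl)-2-oxoethyl]-6,7-dimethyl-1,4-dioxaspiro[4.5]dec-8-en-8-yl triflate | O=Cc1occc1C(=O)C[C@@]1(C)[C@H](C)C2(OCCO2)CC=C1OS(=O)(=O)C(F)(F)F | intermediate
16 | tricyclic C1 carbinol (C5=C10, C7 ethylene ketal, C12 ketone, 8α,9α-dimethyl; C1 epimers) | O=C1C[C@@]2(C)[C@H](C)C3(OCCO3)CC=C2C(O)c2occc21 | intermediate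
17 | tricyclic dienone (C1 and C12 ketones, C5=C10, C7 ketal) | O=C1C[C@@]2(C)[C@H](C)C3(OCCO3)CC=C2C(=O)c2occc21 | intermediate
18 | magnesium C1 enolate bearing the 5-silylmethyl group | O=C1C[C@@]2(C)[C@H](C)C3(OCCO3)CC(C[Si](C)(C)OC(C)C)C2=C(O[Mg]Cl)c2occc21 | intermediate (not isolated)
19 | C1 enol triflate, 5-[(isopropoxydimethylsilyl)methyl], C7 ketal, C12 ketone (C5 not controlled) | O=C1C[C@@]2(C)[C@H](C)C3(OCCO3)CC(C[Si](C)(C)OC(C)C)C2=C(OS(=O)(=O)C(F)(F)F)c2occc21 | intermediate
20 | 19-hydroxy enol triflate, C7 ketal | O=C1C[C@@]2(C)[C@H](C)C3(OCCO3)CC(CO)C2=C(OS(=O)(=O)C(F)(F)F)c2occc21 | intermediate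
21 | 19-hydroxy 7,12-diketone enol triflate | O=C1C[C@@]2(C)[C@H](C)C(=O)CC(CO)C2=C(OS(=O)(=O)C(F)(F)F)c2occc21 | intermediate
22 | 7α,19-diol enol triflate | O=C1C[C@@]2(C)[C@H](C)[C@H](O)CC(CO)C2=C(OS(=O)(=O)C(F)(F)F)c2occc21 | intermediate
23 | acryloyl chloride | C=CC(=O)Cl | starting material
24 | 19-acrylate 7α-alcohol enol triflate | O=C1C[C@@]2(C)[C@H](C)[C@H](O)CC(COC(=O)C=C)C2=C(OS(=O)(=O)C(F)(F)F)c2occc21 | intermediate
25 | 19-acrylate 7α-acetate enol triflate | O=C1C[C@@]2(C)[C@H](C)[C@H](OC(C)=O)CC(COC(=O)C=C)C2=C(OS(=O)(=O)C(F)(F)F)c2occc21 | intermediate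
26 | allylic alcohol (C2 hydroxymethyl on C1=C10) | O=C1C[C@@]2(C)[C@H](C)[C@H](OC(C)=O)CC(COC(=O)C=C)C2=C(CO)c2occc21 | intermediate
27 | enal (C2 aldehyde on C1=C10) | O=C1C[C@@]2(C)[C@H](C)[C@H](OC(C)=O)CC(COC(=O)C=C)C2=C(C=O)c2occc21 | intermediate
28 | tricyclic siloxydiene acrylate (key-step precursor) | C=CC(=O)OCC1=C2/C(=C/O[Si](C)(C)C(C)(C)C)c3occc3C(=O)C[C@@]2(C)[C@H](C)[C@H](OC(C)=O)C1 | intermediate
29 | pentacyclic cycloadduct (C1=C10, saturated cis-lactone, 2β-OTBS) | CC(=O)O[C@@H]1C[C@@]23COC(=O)[C@@H]2C[C@@H](O[Si](C)(C)C(C)(C)C)C4=C3[C@](C)([C@@H]1C)CC(=O)c5ccoc45 | intermediate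
30 | 2β-allylic alcohol | CC(=O)O[C@@H]1C[C@@]23COC(=O)[C@@H]2C[C@@H](O)C4=C3[C@](C)([C@@H]1C)CC(=O)c5ccoc45 | intermediate
31 | C2 enone (C1=C10) | CC(=O)O[C@@H]1C[C@@]23COC(=O)[C@@H]2CC(=O)C4=C3[C@](C)([C@@H]1C)CC(=O)c5ccoc45 | intermediate
32 | saturated C2 ketone (H1 α, H10 β) | CC(=O)O[C@@H]1C[C@@]23COC(=O)[C@@H]2CC(=O)[C@H]2c4occc4C(=O)C[C@@](C)([C@@H]1C)[C@@H]23 | intermediate
33 | 2,12-bis(trimethylsilyl) enol ether (C2=C3, C11=C12) | CC(=O)O[C@@H]1C[C@@]23COC(=O)[C@@H]2C=C(O[Si](C)(C)C)[C@H]2c4occc4C(O[Si](C)(C)C)=C[C@@](C)([C@@H]1C)[C@@H]23 | intermediate (not isolated)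
34 | C3=C4 ene-dione | CC(=O)O[C@@H]1C[C@@]23COC(=O)C2=CC(=O)[C@H]2c4occc4C(=O)C[C@@](C)([C@@H]1C)[C@@H]23 | intermediate
35 | CNP0182929.1 | CC(=O)O[C@@H]1C[C@@]23COC(=O)C2=C[C@H](O)[C@H]2c4occc4C(=O)C[C@@](C)([C@@H]1C)[C@@H]23 | target

**Totals.** Total step count: 23. Longest linear sequence: 23 steps (1 to 35); compounds 6, 11 and 23 enter as purchased building blocks.

**Steps most likely to fail**

Step 18. The cycloaddition may be too slow, because the ester tether rarely populates the reactive conformation and its regiochemistry opposes the polarity of the siloxydiene. A [1,5]-hydrogen shift from C19 to C2, loss of the allylic acrylate, or incomplete facial selectivity could then take over. The fallback replaces the acrylate by a doubly activated fumarate, which reacts at lower temperature and has no polar bias between C3 and C4; the extra ester is removed once C2 is a ketone. It sets out from 22. Ethyl fumaroyl chloride (collidine, −78 °C) gives the 19-(ethyl fumarate) 7α-alcohol F1, and acetylation gives the 7α-acetate F2. Stille hydroxymethylation gives the allylic alcohol F3, MnO2 the enal F4, and TBSOTf/Et3N the fumarate siloxydiene F5. Heating in toluene (about 110 °C, BHT) should give the cycloadduct F6 with an ethoxycarbonyl group on C3 (C3 configuration inconsequential). HF·pyridine then gives the 2β-alcohol F7 and Dess–Martin oxidation the β-keto ester enone F8. Krapcho dealkoxycarbonylation (LiCl, wet DMSO, 130 °C) returns the route at 31.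

Step 21. Hydrogen-atom transfer to C10, a tetrasubstituted carbon between two quaternary centres, may be too slow, or the hydrogen may arrive without face control. The fallback uses hydroxyl-directed homogeneous hydrogenation in place of radical reduction and sets out from 30. [Ir(cod)(PCy3)(py)]PF6 under H2 in CH2Cl2 should deliver both hydrogens syn to the 2β-hydroxyl and give the 1β-H,10β-H saturated alcohol F9. Dess–Martin oxidation gives the C1-epimeric ketone F10, and DBU equilibrates C1 to return the route at 32.

Step 15. Transfer of the hydroxymethyl group from tin to palladium is slow and may lose out to reduction or decomposition of the hindered tetrasubstituted enol triflate. The fallback brings C2 in as part of a vinyl group and sets out from 25. Stille coupling with tributyl(vinyl)stannane (Pd(PPh3)4, LiCl, dioxane) gives the 1-vinyl diene F11. Lemieux–Johnson cleavage (OsO4 cat., NaIO4, 2,6-lutidine, dioxane/H2O) of the terminal, most electron-rich alkene returns the route at 27.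

**Further compounds**

F1 | step 18 | 19-(ethyl fumarate) 7α-alcohol enol triflate | O=C1C[C@@]2(C)[C@H](C)[C@H](O)CC(COC(=O)/C=C/C(=O)OCC)C2=C(OS(=O)(=O)C(F)(F)F)c2occc21
F2 | step 18 | 19-(ethyl fumarate) 7α-acetate enol triflate | O=C1C[C@@]2(C)[C@H](C)[C@H](OC(C)=O)CC(COC(=O)/C=C/C(=O)OCC)C2=C(OS(=O)(=O)C(F)(F)F)c2occc21
F3 | step 18 | fumarate allylic alcohol (C2 hydroxymethyl) | O=C1C[C@@]2(C)[C@H](C)[C@H](OC(C)=O)CC(COC(=O)/C=C/C(=O)OCC)C2=C(CO)c2occc21
F4 | step 18 | fumarate enal | O=C1C[C@@]2(C)[C@H](C)[C@H](OC(C)=O)CC(COC(=O)/C=C/C(=O)OCC)C2=C(C=O)c2occc21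
F5 | step 18 | fumarate siloxydiene | CCOC(=O)/C=C/C(=O)OCC1=C2/C(=C/O[Si](C)(C)C(C)(C)C)c3occc3C(=O)C[C@@]2(C)[C@H](C)[C@H](OC(C)=O)C1
F6 | step 18 | cycloadduct with 3-ethoxycarbonyl group | CC(=O)O[C@@H]1C[C@@]23COC(=O)[C@@H]2C(C(=O)OCC)[C@@H](O[Si](C)(C)C(C)(C)C)C4=C3[C@](C)([C@@H]1C)CC(=O)c5ccoc45
F7 | step 18 | 3-ethoxycarbonyl 2β-alcohol | CC(=O)O[C@@H]1C[C@@]23COC(=O)[C@@H]2C(C(=O)OCC)[C@@H](O)C4=C3[C@](C)([C@@H]1C)CC(=O)c5ccoc45
F8 | step 18 | 3-ethoxycarbonyl C2 enone (β-keto ester) | CC(=O)O[C@@H]1C[C@@]23COC(=O)[C@@H]2C(C(=O)OCC)C(=O)C4=C3[C@](C)([C@@H]1C)CC(=O)c5ccoc45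
F9 | step 21 | 1β-H,10β-H saturated 2β-alcohol | CC(=O)O[C@@H]1C[C@@]23COC(=O)[C@@H]2C[C@@H](O)[C@@H]2c4occc4C(=O)C[C@@](C)([C@@H]1C)[C@@H]23
F10 | step 21 | 1β-H saturated C2 ketone (C1 epimer of 32) | CC(=O)O[C@@H]1C[C@@]23COC(=O)[C@@H]2CC(=O)[C@@H]2c4occc4C(=O)C[C@@](C)([C@@H]1C)[C@@H]23
F11 | step 15 | 1-vinyl diene | O=C1C[C@@]2(C)[C@H](C)[C@H](OC(C)=O)CC(COC(=O)C=C)C2=C(C=C)c2occc21
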